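The route rests on cutting the cyclobutane of the caryophyllane half across C1–C9 and C10–C11. Because this four-membered ring (C1, C9, C10, C11; gem-dimethyl C11 beside C1) is bonded via C9 to the spiro ether carbon C8 of the pyran, C9 and C10 are traced back to an ethynyl substituent on C8, and C1 and C11 to the terminal prenyl double bond of the C8 side chain. One gold-catalysed alkyne–alkene [2+2] cycloaddition then creates both bonds, the cyclobutene, the nine-membered carbocycle and the C1 stereocentre. Its precursor is a (2S,4R)-2-ethynylchromane-5,7-dione whose side chain holds a Z-enone (C5=O, C3=C4) and ends in the prenyl alkene.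

Key step: step 10

Numbering: caryophyllane numbers C1–C11 for the carbocyclic half; chromene numbers with primes for the pyran-dione half (C2′ = C8, C4′ bears the isobutyl group).

Assumption: the cinchona primary amine of step 3 is assigned the sense that gives 4′R by analogy with iminium Michael additions of cyclic 1,3-diones to alkyl enones; should the sense be opposite, the pseudoenantiomeric 9-amino-9-deoxy-epi-quinidine is used.

Step 1
Reactants: 1 methyl 5-bromo-4-oxopentanoate
Product: 3 methyl 4-oxo-5-(triphenyl-λ5-phosphanylidene)pentanoate, via phosphonium bromide 2 (not isolated)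
Conditions: PPh3, toluene, rt; then Na2CO3 (aq), CH2Cl2
Reagents that add atoms: triphenylphosphine, c1ccc(cc1)P(c1ccccc1)c1ccccc1
Why: SN2 alkylation of the phosphine by the primary α-bromo ketone and deprotonation of the acidic salt should give the stabilised acyl ylide (Wittig reagent preparation) without touching the methyl ester.

Step 2
Reactants: 3 methyl 4-oxo-5-(triphenyl-λ5-phosphanylidene)pentanoate; 4 isovaleraldehyde
Product: 5 methyl (E)-8-methyl-4-oxonon-5-enoate
Conditions: toluene, 80 °C, sealed tube
Reagents that add atoms: none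
Why: Wittig olefination with a stabilised keto ylide is reliably E-selective and avoids the regiochemical ambiguity of a direct aldol condensation on a levulinate.

Step 3
Reactants: 5 methyl (E)-8-methyl-4-oxonon-5-enoate; 6 syncarpic acid
Product: 8 methyl 3-[(4R)-4-isobutyl-6,6,8,8-tetramethyl-5,7-dioxo-5,6,7,8-tetrahydro-4H-chromen-2-yl]propanoate, via hemiketal 7 (not isolated)
Conditions: 9-amino-9-deoxy-epi-quinine (20 mol%), TFA (40 mol%), CH2Cl2, rt; then p-TsOH (cat.), 4 Å MS, toluene, 60 °C
Reagents that add atoms: none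
Why: Iminium-activated enantioselective Michael addition of the cyclic 1,3-dione carbon to the enone, in which the chiral primary amine shields one face of the β-carbon and so sets C4′ as R, is followed by hemiketalisation and acid-catalysed dehydration to the 4H-pyran enol ether.

Step 4
Reactants: 8 methyl 3-[(4R)-4-isobutyl-6,6,8,8-tetramethyl-5,7-dioxo-5,6,7,8-tetrahydro-4H-chromen-2-yl]propanoate
Product: 9 methyl 3-[(2S,4R)-4-isobutyl-6,6,8,8-tetramethyl-5,7-dioxo-2-{[tri(propan-2-yl)silyl]ethynyl}-3,4,5,6,7,8-hexahydro-2H-chromen-2-yl]propanoate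
Conditions: Fe(acac)3 (30 mol%), PhSiH3, TIPS–C≡C–SO2Ph, EtOH/(CH2OH)2, 60 °C
Reagents that add atoms: triisopropyl[(phenylsulfonyl)ethynyl]silane, CC(C)[Si](C#CS(=O)(=O)c1ccccc1)(C(C)C)C(C)C
Why: Markovnikov metal-hydride hydrogen-atom transfer to the enol ether gives the tertiary α-oxy radical at C8 (C2′), which adds to the alkynyl sulfone and expels the sulfonyl radical (radical hydroalkynylation); the alkyne should enter on the face opposite the pseudoaxial isobutyl group, setting C8 as S with the alkyne trans to isobutyl.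

Step 5
Reactants: 9 methyl 3-[(2S,4R)-4-isobutyl-6,6,8,8-tetramethyl-5,7-dioxo-2-{[tri(propan-2-yl)silyl]ethynyl}-3,4,5,6,7,8-hexahydro-2H-chromen-2-yl]propanoate
Product: 10 N-methoxy-N-methyl-3-[(2S,4R)-4-isobutyl-6,6,8,8-tetramethyl-5,7-dioxo-2-{[tri(propan-2-yl)silyl]ethynyl}-3,4,5,6,7,8-hexahydro-2H-chromen-2-yl]propanamide
Conditions: MeNHOMe·HCl, i-PrMgCl, THF, −20 °C
Reagents that add atoms: N,O-dimethylhydroxylamine hydrochloride, CNOC.Cl
Why: Aminolysis of the unhindered methyl ester by the magnesium amide (Weinreb amide synthesis) should be selective because both ring carbonyls are flanked by quaternary carbons and the silyl alkyne is inert.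

Step 6
Reactants: 10 N-methoxy-N-methyl-3-[(2S,4R)-4-isobutyl-6,6,8,8-tetramethyl-5,7-dioxo-2-{[tri(propan-2-yl)silyl]ethynyl}-3,4,5,6,7,8-hexahydro-2H-chromen-2-yl]propanamide
Product: 11 3-[(2S,4R)-2-ethynyl-4-isobutyl-6,6,8,8-tetramethyl-5,7-dioxo-3,4,5,6,7,8-hexahydro-2H-chromen-2-yl]-N-methoxy-N-methylpropanamide
Conditions: TBAF, THF, 0 °C
Reagents that add atoms: none
Why: Fluoride-induced protodesilylation of the alkynylsilane is placed here because the Weinreb amide tolerates fluoride, whereas the later skipped Z-dienone would be sensitive to base.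

Step 7
Reactants: 12 4-methylpent-3-en-1-ol
Product: 13 4-methylpent-3-enal
Conditions: DMP, CH2Cl2, 0 °C → rt; used at once as a solution
Reagents that add atoms: none
Why: Dess–Martin oxidation under non-basic conditions should give the β,γ-unsaturated aldehyde without migration of the double bond into conjugation.

Step 8
Reactants: 13 4-methylpent-3-enal
Product: 14 (Z)-2-iodo-6-methylhepta-2,5-diene
Conditions: EtPPh3I, n-BuLi, THF, 0 °C; I2, −78 °C; NaN(SiMe3)2, −20 °C; then 13, −78 °C → rt
Reagents that add atoms: ethyltriphenylphosphonium iodide, CC[P+](c1ccccc1)(c1ccccc1)c1ccccc1.[I-]; iodine, II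
Why: Stork–Zhao olefination with the α-iodo ylide gives 2-iodo-2-alkenes with iodine cis to the chain, and this Z geometry is what later becomes the Z-enone.

Step 9
Reactants: 11 3-[(2S,4R)-2-ethynyl-4-isobutyl-6,6,8,8-tetramethyl-5,7-dioxo-3,4,5,6,7,8-hexahydro-2H-chromen-2-yl]-N-methoxy-N-methylpropanamide; 14 (Z)-2-iodo-6-methylhepta-2,5-diene
Product: 16 (2S,4R)-2-[(4Z)-4,8-dimethyl-3-oxonona-4,7-dien-1-yl]-2-ethynyl-4-isobutyl-6,6,8,8-tetramethyl-3,4-dihydro-2H-chromene-5,7(6H,8H)-dione, via alkenyllithium 15 (not isolated)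
Conditions: 14 (2.6 equiv), t-BuLi (5.2 equiv), Et2O, −78 °C; then 11, THF, −78 °C; NH4Cl (aq), −78 °C
Reagents that add atoms: none
Why: Iodine–lithium exchange retains the alkene geometry and the alkenyllithium adds once to the Weinreb amide through the chelated tetrahedral intermediate (Weinreb ketone synthesis); one equivalent is spent on the acetylenic C–H, and the cold quench releases the Z-enone with its free alkyne and no later exposure to base.

Step 10
Reactants: 16 (2S,4R)-2-[(4Z)-4,8-dimethyl-3-oxonona-4,7-dien-1-yl]-2-ethynyl-4-isobutyl-6,6,8,8-tetramethyl-3,4-dihydro-2H-chromene-5,7(6H,8H)-dione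
Product: 17 (1S,3Z,8S,4′R)-4′-isobutyl-4,11,11,6′,6′,8′,8′-heptamethylspiro[bicyclo[7.2.0]undeca-3,9-diene-8,2′-chromane]-5,5′,7′-trione (caryophyllane numbering; C9=C10 is the cyclobutene double bond)
Conditions: [(tBuXPhos)Au(NCMe)][B(C6H3-3,5-(CF3)2)4] (10 mol%), 4 Å MS, CH2Cl2, 1 mM by syringe-pump addition of 16, 25 → 40 °C
Reagents that add atoms: none
Why: Proposed new method: cationic monovalent gold π-activates the terminal alkyne, the prenyl alkene attacks the internal carbon C9 through its less substituted carbon C1 anti to the metal, and the resulting cyclopropyl gold carbene (equivalently a C11 tertiary cation with an alkenyl-gold at C10) collapses by C10–C11 bond formation with release of the catalyst, the polarity that puts CMe2 next to C10. The closest known reaction type is the gold-catalysed [2+2] cycloaddition of terminal aryl alkynes with alkenes and its macrocyclic enyne variant, which give cyclobutenes of the same regiochemistry; a nine-membered closure from an alkyl alkyne carrying a propargylic ether has not been shown. The nine-membered carbocycle closes by 9-exo-dig attack (C1 on C9), and the cyclobutene by four-membered recombination of the cation with the alkenyl-gold carbon (C11 on C10), formally a ring expansion of the cyclopropyl carbene. C1, the only new stereocentre, is controlled by C8: the alkene must approach C9 anti to the ligated gold, the small pyran oxygen is expected to lie on the gold side, and the Z-enone turn should then return C2 to C1 from the face opposite C7, which gives the required C1/C8 relationship. The step needs chemoselectivity for the prenyl alkene over C3=C4 and over oxygen nucleophiles, which the enone conjugation of C3=C4, the reversibility of carbonyl-oxygen addition under dry base-free conditions and the bulky biaryl phosphine with a non-coordinating borate are meant to secure, while the Z alkene, quaternary C8 and high dilution favour ring closure over oligomers.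

Step 11
Reactants: 17 (1S,3Z,8S,4′R)-4′-isobutyl-4,11,11,6′,6′,8′,8′-heptamethylspiro[bicyclo[7.2.0]undeca-3,9-diene-8,2′-chromane]-5,5′,7′-trione
Product: 18 (1R,3Z,8S,9S,4′R)-4′-isobutyl-4,11,11,6′,6′,8′,8′-heptamethylspiro[bicyclo[7.2.0]undec-3-ene-8,2′-chromane]-5,5′,7′-trione (trans-fused cyclobutane)
Conditions: Co(dpm)2 (20 mol%), PhSiH3, t-BuOOH, i-PrOH, 22 °C, degassed
Reagents that add atoms: none
Why: Metal-hydride hydrogen-atom-transfer hydrogenation: the cobalt hydride, as in Mukaiyama-type hydrofunctionalisations, should transfer H• to C10 of the strained electron-rich cyclobutene rather than to the enone or the vinylogous ester, and the tertiary C9 radical should then take up hydrogen so that C8 ends trans to C2, the less strained trans ring fusion (C9 S).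

Step 12
Reactants: 18 (1R,3Z,8S,9S,4′R)-4′-isobutyl-4,11,11,6′,6′,8′,8′-heptamethylspiro[bicyclo[7.2.0]undec-3-ene-8,2′-chromane]-5,5′,7′-trione
Product: 19 tomentodione O
Conditions: (S)-2-methyl-CBS-oxazaborolidine, catecholborane, toluene, −78 °C
Reagents that add atoms: none
Why: Corey–Bakshi–Shibata reduction: the (S)-oxazaborolidine should bind the C5 ketone with the α-methylalkenyl side as the large group and deliver hydride 1,2 under reagent control to give the 5R allylic alcohol, while the two ring carbonyls, deactivated or flanked by quaternary carbons, stay untouched.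

Compound list
1 | methyl 5-bromo-4-oxopentanoate (methyl 5-bromolevulinate) | COC(=O)CCC(=O)CBr | starting material
2 | (5-methoxy-2,5-dioxopentyl)triphenylphosphonium bromide | COC(=O)CCC(=O)C[P+](c1ccccc1)(c1ccccc1)c1ccccc1.[Br-] | intermediate (not isolated)
3 | methyl 4-oxo-5-(triphenyl-λ5-phosphanylidene)pentanoate | COC(=O)CCC(=O)C=P(c1ccccc1)(c1ccccc1)c1ccccc1 | intermediate
4 | isovaleraldehyde (3-methylbutanal) | CC(C)CC=O | starting material
5 | methyl (E)-8-methyl-4-oxonon-5-enoate | COC(=O)CCC(=O)/C=C/CC(C)C | intermediate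
6 | syncarpic acid (2,2,4,4-tetramethylcyclohexane-1,3,5-trione) | CC1(C)C(=O)CC(=O)C(C)(C)C1=O | starting material
7 | methyl 3-[(4R)-2-hydroxy-4-isobutyl-6,6,8,8-tetramethyl-5,7-dioxo-3,4,5,6,7,8-hexahydro-2H-chromen-2-yl]propanoate (hemiketal, both C2′ epimers) | COC(=O)CCC1(O)C[C@@H](CC(C)C)C2=C(O1)C(C)(C)C(=O)C(C)(C)C2=O | intermediate (not isolated)
8 | methyl 3-[(4R)-4-isobutyl-6,6,8,8-tetramethyl-5,7-dioxo-5,6,7,8-tetrahydro-4H-chromen-2-yl]propanoate | COC(=O)CCC1=C[C@@H](CC(C)C)C2=C(O1)C(C)(C)C(=O)C(C)(C)C2=O | intermediate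
9 | methyl 3-[(2S,4R)-4-isobutyl-6,6,8,8-tetramethyl-5,7-dioxo-2-{[tri(propan-2-yl)silyl]ethynyl}-3,4,5,6,7,8-hexahydro-2H-chromen-2-yl]propanoate | CC(C)[Si](C(C)C)(C(C)C)C#C[C@]1(CCC(=O)OC)C[C@@H](CC(C)C)C2=C(O1)C(C)(C)C(=O)C(C)(C)C2=O | intermediate
10 | N-methoxy-N-methyl-3-[(2S,4R)-4-isobutyl-6,6,8,8-tetramethyl-5,7-dioxo-2-{[tri(propan-2-yl)silyl]ethynyl}-3,4,5,6,7,8-hexahydro-2H-chromen-2-yl]propanamide | CC(C)[Si](C(C)C)(C(C)C)C#C[C@]1(CCC(=O)N(C)OC)C[C@@H](CC(C)C)C2=C(O1)C(C)(C)C(=O)C(C)(C)C2=O | intermediate
11 | 3-[(2S,4R)-2-ethynyl-4-isobutyl-6,6,8,8-tetramethyl-5,7-dioxo-3,4,5,6,7,8-hexahydro-2H-chromen-2-yl]-N-methoxy-N-methylpropanamide | C#C[C@]1(CCC(=O)N(C)OC)C[C@@H](CC(C)C)C2=C(O1)C(C)(C)C(=O)C(C)(C)C2=O | intermediate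
12 | 4-methylpent-3-en-1-ol | CC(C)=CCCO | starting material
13 | 4-methylpent-3-enal | CC(C)=CCC=O | intermediate
14 | (Z)-2-iodo-6-methylhepta-2,5-diene | C/C(I)=C/CC=C(C)C | intermediate
15 | [(2E)-6-methylhepta-2,5-dien-2-yl]lithium | [Li]/C(C)=C\CC=C(C)C | intermediate (not isolated)
16 | (2S,4R)-2-[(4Z)-4,8-dimethyl-3-oxonona-4,7-dien-1-yl]-2-ethynyl-4-isobutyl-6,6,8,8-tetramethyl-3,4-dihydro-2H-chromene-5,7(6H,8H)-dione (seco ethynyl Z-enone) | C#C[C@]1(CCC(=O)/C(C)=C\CC=C(C)C)C[C@@H](CC(C)C)C2=C(O1)C(C)(C)C(=O)C(C)(C)C2=O | intermediate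
17 | (1S,3Z,8S,4′R)-4′-isobutyl-4,11,11,6′,6′,8′,8′-heptamethylspiro[bicyclo[7.2.0]undeca-3,9-diene-8,2′-chromane]-5,5′,7′-trione (caryophyllane numbering; cyclobutene C9=C10, Z-cyclononenone) | C/C1=C/C[C@@H]2C(=CC2(C)C)[C@]2(CCC1=O)C[C@@H](CC(C)C)C1=C(O2)C(C)(C)C(=O)C(C)(C)C1=O | intermediate
18 | (1R,3Z,8S,9S,4′R)-4′-isobutyl-4,11,11,6′,6′,8′,8′-heptamethylspiro[bicyclo[7.2.0]undec-3-ene-8,2′-chromane]-5,5′,7′-trione (caryophyllane numbering; H1 and H9 trans) | C/C1=C/C[C@@H]2[C@H](CC2(C)C)[C@]2(CCC1=O)C[C@@H](CC(C)C)C1=C(O2)C(C)(C)C(=O)C(C)(C)C1=O | intermediate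
19 | tomentodione O, (1R,3Z,5R,8S,9S,4′R)-5-hydroxy-4′-isobutyl-4,11,11,6′,6′,8′,8′-heptamethylspiro[bicyclo[7.2.0]undec-3-ene-8,2′-chromane]-5′,7′-dione (caryophyllane numbering) | C/C1=C/C[C@@H]2[C@H](CC2(C)C)[C@]2(CC[C@H]1O)C[C@@H](CC(C)C)C1=C(O2)C(C)(C)C(=O)C(C)(C)C1=O | target

Total step count: 12. Longest linear sequence: 10 steps (steps 1–6 and 9–12); steps 7 and 8 form the side branch to the alkenyl iodide.

Steps most likely to fail

Step 10 (gold [2+2], new method). The nine-membered closure may be outrun by intermolecular alkyne–alkene addition, giving oligomers. The C5 carbonyl oxygen may add to the activated alkyne and drain material into hydration or alkyne–carbonyl metathesis. The alkene may also approach C9 with the wrong face, giving the C1 epimer. The fallback uses known chemistry and takes the trans-fused cyclobutane from the chiral pool; it sets out from 6 and 4 and comes back to the route at 19. Commercial (−)-caryophyllene oxide F1 is isomerised with a hindered aluminium amide, Et2Al(tmp) (tmp = 2,2,6,6-tetramethylpiperidide), in toluene at 0 °C. This epoxide-to-allylic-alcohol opening leaves the C5–O bond untouched, and the endocyclic isomer (1R,3Z,5R,9S)-caryophylla-3,8(13)-dien-5-ol F2 is separated from the exocyclic isomer. Knoevenagel condensation of 6 with 4 (ethylenediammonium diacetate, warm toluene) generates the enetrione 6-(3-methylbutylidene)-2,2,4,4-tetramethylcyclohexane-1,3,5-trione F3 in the flask. F3 should add as a heterodiene to the exocyclic C8=C13 methylene of F2 (inverse-demand hetero-Diels–Alder reaction) and form the spiro pyran of 19, which would have to be separated from its C8 and C4′ diastereomers.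

Step 11 (hydrogen-atom-transfer hydrogenation). Hydrogen-atom transfer to the conjugated C3=C4 bond (conjugate reduction of the enone) may compete with transfer to the hindered cyclobutene carbon C10. Hydrogen may also be delivered to the C9 radical on the face of H1, which would give the cis ring fusion. The fallback removes the conjugated acceptor before the radical step; it sets out from 17 and comes back at 19. Corey–Bakshi–Shibata reduction of 17 ((S)-2-methyl-CBS-oxazaborolidine, catecholborane) should give the cyclobutene allylic alcohol F4. Silylation (TBSOTf, 2,6-lutidine) gives the tert-butyldimethylsilyl ether F5, in which C5 is sp3 and the bulky silyl ether shields C3=C4. Hydrogen-atom-transfer hydrogenation of the strained cyclobutene (Mn(dpm)3, PhSiH3, t-BuOOH, i-PrOH) should then give the silyl ether F6, and TBAF releases 19. If the cis fusion persists in this series as well, the chiral-pool fallback described for step 10 applies.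

Step 4 (radical hydroalkynylation). The C8 radical may be reduced before it is trapped, which amounts to net hydrogenation of the enol ether. The sulfone may also add on the face of the isobutyl group, giving low diastereoselectivity. The fallback replaces the radical by the cation; it sets out from 8 and comes back at 9. Acid-catalysed addition of methanol to the enol ether (camphorsulfonic acid, MeOH) gives the mixed methyl ketal F7. BF3·OEt2 in CH2Cl2/MeCN then generates the cyclic oxocarbenium ion, which is captured by potassium trifluoro{[tri(propan-2-yl)silyl]ethynyl}borate. The nucleophile should again enter anti to the pseudoaxial isobutyl group and deliver 9.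

Further compounds
F1 | step 10 | (−)-caryophyllene oxide, (1R,4R,5R,9S), commercial | C[C@@]12CC[C@@H]3[C@H](CC3(C)C)C(=C)CC[C@H]1O2
F2 | step 10 | (1R,3Z,5R,9S)-caryophylla-3,8(13)-dien-5-ol | C/C1=C/C[C@@H]2[C@H](CC2(C)C)C(=C)CC[C@H]1O
F3 | step 10 | 6-(3-methylbutylidene)-2,2,4,4-tetramethylcyclohexane-1,3,5-trione | CC(C)CC=C1C(=O)C(C)(C)C(=O)C(C)(C)C1=O
F4 | step 11 | (1S,3Z,5R,8S,4′R)-5-hydroxy-4′-isobutyl-4,11,11,6′,6′,8′,8′-heptamethylspiro[bicyclo[7.2.0]undeca-3,9-diene-8,2′-chromane]-5′,7′-dione (9,10-didehydro 19) | C/C1=C/C[C@@H]2C(=CC2(C)C)[C@]2(CC[C@H]1O)C[C@@H](CC(C)C)C1=C(O2)C(C)(C)C(=O)C(C)(C)C1=O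
F5 | step 11 | 5-O-tert-butyldimethylsilyl ether of F4 | C/C1=C/C[C@@H]2C(=CC2(C)C)[C@]2(CC[C@H]1O[Si](C)(C)C(C)(C)C)C[C@@H](CC(C)C)C1=C(O2)C(C)(C)C(=O)C(C)(C)C1=O
F6 | step 11 | 5-O-tert-butyldimethylsilyl ether of 19 | C/C1=C/C[C@@H]2[C@H](CC2(C)C)[C@]2(CC[C@H]1O[Si](C)(C)C(C)(C)C)C[C@@H](CC(C)C)C1=C(O2)C(C)(C)C(=O)C(C)(C)C1=O
F7 | step 4 | methyl 3-[(4R)-4-isobutyl-2-methoxy-6,6,8,8-tetramethyl-5,7-dioxo-3,4,5,6,7,8-hexahydro-2H-chromen-2-yl]propanoate (methyl ketal, both C2′ epimers) | COC(=O)CCC1(OC)C[C@@H](CC(C)C)C2=C(O1)C(C)(C)C(=O)C(C)(C)C2=O
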